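Drimane numbering is used throughout: ring A is C1–C5 plus C10, ring B is C5–C10, C11 is the OCH2 carbon on C9 and C12 the exocyclic CH2 on C8.
Retrosynthesis cuts the C3 ester and the C11–O aryl ether, then the C9–C11 bond (ester from an enol triflate), then the C3–C4 bond of ring A, and last the C10–C1 and C10–CH3 bonds of a doubly alkylated (S)-carvone.
Ring A can be closed at C3–C4 because C4 is a gem-dimethyl quaternary carbon next to oxygenated C3: a tertiary C4 radical made from the isopropenyl group on C5 adds to a C3 aldehyde at the end of the three-carbon chain on C10.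
Forward, ring B is the carvone ring (its carbonyl is C9, its ring methyl is C12, its isopropenyl carbon is C4); C10 is made quaternary, the allyl group becomes the aldehyde, ring A is closed, and C11, the exocyclic alkene, the coumarin ether and the isovalerate follow.
C5 comes from (S)-carvone, C10 from allylation anti to the isopropenyl group, C3 from the chair-like radical closure (oxygen equatorial), and C9 from protonation of an ester dienolate on the face opposite to the C10 methyl.

Key step: step 6

Remark: the substrate of the key step carries the future C12 as a spectator methyl on C8; compounds 8–13 are drawn as the C8 epimer expected after equilibration (methyl equatorial), and the other epimer would converge at enol triflate 15.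

Step 1
Reactants: 1 (S)-(+)-carvone [(5S)-2-methyl-5-(prop-1-en-2-yl)cyclohex-2-en-1-one]
Product: 3 (5S,6R)-2,6-dimethyl-5-(prop-1-en-2-yl)cyclohex-2-en-1-one (trans-6-methylcarvone), via lithium dienolate 2 (not isolated)
Conditions: LiN(i-Pr)2, THF, −78 °C; MeI, −78 → 0 °C
Reagents that add atoms: iodomethane, CI
Why: Kinetic deprotonation of the enone at C6 gives the cross-conjugated dienolate, and enolate alkylation with MeI, a standard reaction of carvone, is expected to enter mainly anti to the neighbouring isopropenyl group; the C6 configuration is of no consequence because C6 is planarised again in step 2.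

Step 2
Reactants: 3 trans-6-methylcarvone; 4 allyl bromide (3-bromoprop-1-ene)
Product: 6 (5R,6R)-2,6-dimethyl-6-(prop-2-en-1-yl)-5-(prop-1-en-2-yl)cyclohex-2-en-1-one (allyl trans to isopropenyl), via lithium dienolate 5 (not isolated)
Conditions: LiN(i-Pr)2, THF, −78 °C; allyl bromide, −78 → 0 °C
Reagents that add atoms: none
Why: Enolate alkylation, in which the reactive allylic bromide should attack the tetrasubstituted dienolate on the face opposite to the pseudo-axial isopropenyl group on the adjacent carbon, so that the future C10 becomes quaternary with the allyl chain trans and the methyl cis to the isopropenyl group, as the trans ring fusion later demands.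

Step 3
Reactants: 6 (5R,6R)-6-allyl-6-methylcarvone
Product: 8 (2R,3R,6S)-2,6-dimethyl-2-(prop-2-en-1-yl)-3-(prop-1-en-2-yl)cyclohexan-1-one, via lithium enolate 7 (not isolated)
Conditions: LiBH(s-Bu)3, THF, −78 °C; MeOH, −78 °C → rt
Reagents that add atoms: none
Why: Conjugate (1,4) hydride reduction, in which the hindered borohydride cannot reach the carbonyl carbon next to the quaternary centre and should add to the unsubstituted β-carbon of the enone while leaving the isolated alkenes alone, after which the methoxide formed on quenching equilibrates the new α-methyl centre (C8) to the equatorial epimer, a centre that is erased in step 8 in any case.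

Step 4
Reactants: 8 (2R,3R,6S)-2-allyl-2,6-dimethyl-3-isopropenylcyclohexanone
Product: 10 (2R,3R,6S)-2-(3-hydroxypropyl)-2,6-dimethyl-3-(prop-1-en-2-yl)cyclohexan-1-one, via alkyldisiamylborane 9 (not isolated)
Conditions: Sia2BH (from BH3·THF and 2-methylbut-2-ene), THF, 0 °C; 30% H2O2, aq NaOH, 0 °C
Reagents that add atoms: hydrogen peroxide, OO
Why: Hydroboration–oxidation, in which disiamylborane should add in the anti-Markovnikov sense to the monosubstituted allyl alkene far faster than to the hindered 1,1-disubstituted isopropenyl alkene or to the carbonyl group buried between two substituted α-carbons, and alkaline peroxide then replaces boron by hydroxyl.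

Step 5
Reactants: 10 (2R,3R,6S)-2-(3-hydroxypropyl)-2,6-dimethyl-3-isopropenylcyclohexanone
Product: 11 3-[(1R,3S,6R)-1,3-dimethyl-2-oxo-6-(prop-1-en-2-yl)cyclohexyl]propanal
Conditions: Dess–Martin periodinane, NaHCO3, CH2Cl2, 0 °C → rt
Reagents that add atoms: none
Why: Dess–Martin oxidation stops at the aldehyde under buffered, non-basic conditions, which should keep the 1,5-keto aldehyde from intramolecular aldol reaction and leave the isopropenyl group untouched.

Step 6
Reactants: 11 3-[(1R,3S,6R)-1,3-dimethyl-2-oxo-6-(prop-1-en-2-yl)cyclohexyl]propanal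
Product: 12 (2S,4aR,6R,8aR)-6-hydroxy-2,5,5,8a-tetramethyl-3,4,4a,5,6,7,8,8a-octahydronaphthalen-1(2H)-one (drimane numbering: 3-hydroxy-4,4,8,10-tetramethyl-trans-decal-9-one, 3-OH equatorial and cis to the C10 methyl)
Conditions: Fe(acac)3 (50 mol %), PhSiH3 (2.5 equiv, added slowly), EtOH, 60 °C, degassed, 0.02 M
Reagents that add atoms: none
Why: Fe(acac)3 and PhSiH3 in ethanol generate a trivalent iron hydride that transfers a hydrogen atom to the CH2 terminus of the isopropenyl group (Markovnikov sense), which creates the second C4 methyl and the tertiary C4 radical; this nucleophilic radical adds to the aldehyde carbon C3, and the resulting alkoxy radical is reduced by divalent iron and protonated by the solvent, which also returns trivalent iron. The closest known reaction type is the iron-hydride HAT-initiated reductive cyclisation of alkene-tethered ketones, together with the intermolecular alkene–aldehyde coupling under the same reagents. Ring A closes in the 6-exo-trig mode on the carbonyl group through a chair transition state in which the C5–C4 and C10–C1 bonds are both equatorial on ring B, so the trans ring fusion is dictated by the existing C5 and C10 centres. The new C3 centre is controlled by that chair: the carbonyl oxygen sits pseudo-equatorial to avoid the syn-axial hydrogens on C1 and C5, and because the addition is reversible the more stable equatorial alkoxy radical should be the one carried on to product, giving the 3R alcohol cis to the C10 methyl. The step needs hydrogen-atom transfer to the alkene only and ring closure faster than a second hydrogen transfer to the radical; the single electron-rich 1,1-disubstituted alkene, high dilution with slow addition of the silane, and the fact that attack on the ring B ketone would require a four-membered ring should secure this.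

Step 7
Reactants: 12 (2S,4aR,6R,8aR)-6-hydroxy-2,5,5,8a-tetramethyloctahydronaphthalen-1(2H)-one
Product: 13 (2S,4aR,6R,8aR)-6-[(tert-butyldimethylsilyl)oxy]-2,5,5,8a-tetramethyl-3,4,4a,5,6,7,8,8a-octahydronaphthalen-1(2H)-one
Conditions: TBSOTf, 2,6-lutidine, CH2Cl2, −78 → 0 °C
Reagents that add atoms: tert-butyldimethylsilyl trifluoromethanesulfonate, CC(C)(C)[Si](C)(C)OS(=O)(=O)C(F)(F)F
Why: Silyl ether formation, for which the silyl triflate and a hindered pyridine base should silylate even the neopentyl-type equatorial alcohol at low temperature, where the doubly α-substituted ketone is not expected to form a silyl enol ether.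

Step 8
Reactants: 13 silyl ether ketone
Product: 15 (4aR,6R,8aR)-6-[(tert-butyldimethylsilyl)oxy]-2,5,5,8a-tetramethyl-3,4,4a,5,6,7,8,8a-octahydronaphthalen-1-yl trifluoromethanesulfonate, via potassium enolate 14 (not isolated)
Conditions: KN(SiMe3)2, THF, −78 → 0 °C; PhNTf2, −78 °C → rt
Reagents that add atoms: N-phenylbis(trifluoromethanesulfonimide), O=S(=O)(N(c1ccccc1)S(=O)(=O)C(F)(F)F)C(F)(F)F
Why: Enol triflate formation, in which the ketone can enolise only toward C8 because C10 bears no hydrogen, so either C8 epimer gives the same potassium enolate and O-sulfonylation fixes the tetrasubstituted C8=C9 double bond, as is known for 2,2,6-trimethylcyclohexanone.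

Step 9
Reactants: 15 enol triflate
Product: 16 methyl (4aS,6R,8aR)-6-[(tert-butyldimethylsilyl)oxy]-2,5,5,8a-tetramethyl-3,4,4a,5,6,7,8,8a-octahydronaphthalene-1-carboxylate
Conditions: Pd(OAc)2 (10 mol %), PPh3, CO (1 atm), MeOH, Et3N, DMF, 65 °C
Reagents that add atoms: carbon monoxide, [C-]#[O+]; methanol, CO
Why: Palladium-catalysed alkoxycarbonylation, in which oxidative addition of the vinyl triflate to zerovalent palladium formed in situ, CO insertion and methanolysis of the acylpalladium species should give the ester that brings in C11, a reaction known for the equally hindered 2,6,6-trimethylcyclohexenyl triflate.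

Step 10
Reactants: 16 conjugated ester
Product: 18 methyl (1R,4aS,6R,8aR)-6-[(tert-butyldimethylsilyl)oxy]-5,5,8a-trimethyl-2-methylidenedecahydronaphthalene-1-carboxylate, via lithium dienolate 17 (not isolated)
Conditions: LiN(i-Pr)2, THF, −78 → −20 °C; AcOH, −78 °C (inverse addition)
Reagents that add atoms: none
Why: Deconjugative protonation of an α,β-unsaturated ester, in which the amide base, guided by the ester carbonyl, should remove a hydrogen from the C12 methyl that lies cis to it (in analogy to the known conversion of β-cyclogeranate esters into γ-cyclogeranates) and the exocyclic dienolate is then protonated irreversibly at C9 from the face opposite to the axial C10 methyl, which places H9 axial and the ester equatorial (9R).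

Step 11
Reactants: 18 β,γ-unsaturated ester
Product: 19 [(1R,4aS,6R,8aR)-6-[(tert-butyldimethylsilyl)oxy]-5,5,8a-trimethyl-2-methylidenedecahydronaphthalen-1-yl]methanol
Conditions: i-Bu2AlH, CH2Cl2, −78 → 0 °C; aq potassium sodium tartrate
Reagents that add atoms: none
Why: Ester reduction with the aluminium hydride at low temperature should give the primary alcohol without epimerising C9 or touching the silyl ether and the exocyclic alkene.

Step 12
Reactants: 19 primary alcohol; 20 umbelliferone (7-hydroxy-2H-chromen-2-one)
Product: 21 7-{[(1R,4aS,6R,8aR)-6-[(tert-butyldimethylsilyl)oxy]-5,5,8a-trimethyl-2-methylidenedecahydronaphthalen-1-yl]methoxy}-2H-chromen-2-one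
Conditions: PPh3, DIAD, THF, 0 °C → rt
Reagents that add atoms: none
Why: Mitsunobu etherification, in which the phenol of umbelliferone (pKa about 8) is acidic enough to protonate the betaine and should displace the oxyphosphonium group at the primary C11 in an SN2 step that involves no stereocentre.

Step 13
Reactants: 21 silyl-protected coumarin ether
Product: 22 7-{[(1R,4aS,6R,8aR)-6-hydroxy-5,5,8a-trimethyl-2-methylidenedecahydronaphthalen-1-yl]methoxy}-2H-chromen-2-one
Conditions: HF·pyridine, pyridine, THF, 0 °C → rt
Reagents that add atoms: none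
Why: Fluoride-induced desilylation, in which pyridine-buffered HF should cleave the hindered secondary silyl ether while the lactone, the aryl ether and the exocyclic alkene tolerate the mildly acidic medium.

Step 14
Reactants: 22 C3 alcohol
Product: 23 (2R,4aR,5R,8aS)-1,1,4a-trimethyl-6-methylidene-5-{[(2-oxo-2H-chromen-7-yl)oxy]methyl}decahydronaphthalen-2-yl 3-methylbutanoate (CNP0295317.1)
Conditions: isovaleric anhydride, DMAP, Et3N, CH2Cl2, rt
Reagents that add atoms: 3-methylbutanoic anhydride, CC(C)CC(=O)OC(=O)CC(C)C
Why: DMAP-catalysed acylation of the equatorial C3 alcohol by the anhydride takes place at oxygen with retention at C3 and should give the target ester.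

Compound list
1 | (S)-(+)-carvone, (5S)-2-methyl-5-(prop-1-en-2-yl)cyclohex-2-en-1-one | C=C(C)[C@H]1CC=C(C)C(=O)C1 | starting material
2 | lithium (3S)-6-methyl-3-(prop-1-en-2-yl)cyclohexa-1,5-dien-1-olate (lithium dienolate of 1) | C=C(C)[C@H]1CC=C(C)C(O[Li])=C1 | intermediate (not isolated)
3 | (5S,6R)-2,6-dimethyl-5-(prop-1-en-2-yl)cyclohex-2-en-1-one (trans-6-methylcarvone) | C=C(C)[C@H]1CC=C(C)C(=O)[C@@H]1C | intermediate
4 | allyl bromide (3-bromoprop-1-ene) | C=CCBr | starting material
5 | lithium (3R)-2,6-dimethyl-3-(prop-1-en-2-yl)cyclohexa-1,5-dien-1-olate (lithium dienolate of 3) | C=C(C)[C@H]1CC=C(C)C(O[Li])=C1C | intermediate (not isolated)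
6 | (5R,6R)-2,6-dimethyl-6-(prop-2-en-1-yl)-5-(prop-1-en-2-yl)cyclohex-2-en-1-one | C=C(C)[C@H]1CC=C(C)C(=O)[C@]1(C)CC=C | intermediate
7 | lithium (5R,6R)-2,6-dimethyl-6-(prop-2-en-1-yl)-5-(prop-1-en-2-yl)cyclohex-1-en-1-olate | C=C(C)[C@H]1CCC(C)=C(O[Li])[C@]1(C)CC=C | intermediate (not isolated)
8 | (2R,3R,6S)-2,6-dimethyl-2-(prop-2-en-1-yl)-3-(prop-1-en-2-yl)cyclohexan-1-one | C=C(C)[C@H]1CC[C@H](C)C(=O)[C@]1(C)CC=C | intermediate
9 | {3-[(1R,3S,6R)-1,3-dimethyl-2-oxo-6-(prop-1-en-2-yl)cyclohexyl]propyl}bis(3-methylbutan-2-yl)borane | C=C(C)[C@H]1CC[C@H](C)C(=O)[C@]1(C)CCCB(C(C)C(C)C)C(C)C(C)C | intermediate (not isolated)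
10 | (2R,3R,6S)-2-(3-hydroxypropyl)-2,6-dimethyl-3-(prop-1-en-2-yl)cyclohexan-1-one | C=C(C)[C@H]1CC[C@H](C)C(=O)[C@]1(C)CCCO | intermediate
11 | 3-[(1R,3S,6R)-1,3-dimethyl-2-oxo-6-(prop-1-en-2-yl)cyclohexyl]propanal | C=C(C)[C@H]1CC[C@H](C)C(=O)[C@]1(C)CCC=O | intermediate
12 | (2S,4aR,6R,8aR)-6-hydroxy-2,5,5,8a-tetramethyl-3,4,4a,5,6,7,8,8a-octahydronaphthalen-1(2H)-one | O=C1[C@@H](C)CC[C@@H]2C(C)(C)[C@H](O)CC[C@@]12C | intermediate
13 | (2S,4aR,6R,8aR)-6-[(tert-butyldimethylsilyl)oxy]-2,5,5,8a-tetramethyl-3,4,4a,5,6,7,8,8a-octahydronaphthalen-1(2H)-one | O=C1[C@@H](C)CC[C@@H]2C(C)(C)[C@H](O[Si](C)(C)C(C)(C)C)CC[C@@]12C | intermediate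
14 | potassium (4aR,6R,8aR)-6-[(tert-butyldimethylsilyl)oxy]-2,5,5,8a-tetramethyl-3,4,4a,5,6,7,8,8a-octahydronaphthalen-1-olate | [K]OC1=C(C)CC[C@@H]2C(C)(C)[C@H](O[Si](C)(C)C(C)(C)C)CC[C@@]12C | intermediate (not isolated)
15 | (4aR,6R,8aR)-6-[(tert-butyldimethylsilyl)oxy]-2,5,5,8a-tetramethyl-3,4,4a,5,6,7,8,8a-octahydronaphthalen-1-yl trifluoromethanesulfonate | O=S(=O)(OC1=C(C)CC[C@@H]2C(C)(C)[C@H](O[Si](C)(C)C(C)(C)C)CC[C@@]12C)C(F)(F)F | intermediate
16 | methyl (4aS,6R,8aR)-6-[(tert-butyldimethylsilyl)oxy]-2,5,5,8a-tetramethyl-3,4,4a,5,6,7,8,8a-octahydronaphthalene-1-carboxylate | COC(=O)C1=C(C)CC[C@@H]2C(C)(C)[C@H](O[Si](C)(C)C(C)(C)C)CC[C@@]12C | intermediate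
17 | lithium [(4aS,6R,8aR)-6-[(tert-butyldimethylsilyl)oxy]-5,5,8a-trimethyl-2-methylideneoctahydronaphthalen-1(2H)-ylidene](methoxy)methanolate (ketene acetal geometry not defined) | COC(O[Li])=C1C(=C)CC[C@@H]2C(C)(C)[C@H](O[Si](C)(C)C(C)(C)C)CC[C@@]12C | intermediate (not isolated)
18 | methyl (1R,4aS,6R,8aR)-6-[(tert-butyldimethylsilyl)oxy]-5,5,8a-trimethyl-2-methylidenedecahydronaphthalene-1-carboxylate | C=C1CC[C@@H]2C(C)(C)[C@H](O[Si](C)(C)C(C)(C)C)CC[C@@]2(C)[C@@H]1C(=O)OC | intermediate
19 | [(1R,4aS,6R,8aR)-6-[(tert-butyldimethylsilyl)oxy]-5,5,8a-trimethyl-2-methylidenedecahydronaphthalen-1-yl]methanol | C=C1CC[C@@H]2C(C)(C)[C@H](O[Si](C)(C)C(C)(C)C)CC[C@@]2(C)[C@@H]1CO | intermediate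
20 | umbelliferone (7-hydroxy-2H-chromen-2-one) | O=c1ccc2ccc(O)cc2o1 | starting material
21 | 7-{[(1R,4aS,6R,8aR)-6-[(tert-butyldimethylsilyl)oxy]-5,5,8a-trimethyl-2-methylidenedecahydronaphthalen-1-yl]methoxy}-2H-chromen-2-one | C=C1CC[C@@H]2C(C)(C)[C@H](O[Si](C)(C)C(C)(C)C)CC[C@@]2(C)[C@@H]1COc1ccc2ccc(=O)oc2c1 | intermediate
22 | 7-{[(1R,4aS,6R,8aR)-6-hydroxy-5,5,8a-trimethyl-2-methylidenedecahydronaphthalen-1-yl]methoxy}-2H-chromen-2-one | C=C1CC[C@@H]2C(C)(C)[C@H](O)CC[C@@]2(C)[C@@H]1COc1ccc2ccc(=O)oc2c1 | intermediate
23 | (2R,4aR,5R,8aS)-1,1,4a-trimethyl-6-methylidene-5-{[(2-oxo-2H-chromen-7-yl)oxy]methyl}decahydronaphthalen-2-yl 3-methylbutanoate (CNP0295317.1) | C=C1CC[C@@H]2C(C)(C)[C@H](OC(=O)CC(C)C)CC[C@@]2(C)[C@@H]1COc1ccc2ccc(=O)oc2c1 | target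

Total step count: 14. Longest linear sequence: 14 steps (1 → 23); allyl bromide 4 and umbelliferone 20 enter as purchased materials.

Steps most likely to fail

Step 6. The two faces of the aldehyde may not be well differentiated in the radical addition, or the alkoxy radical may be trapped before it can equilibrate, so that the axial C3 alcohol accompanies or outweighs 12. The fallback sets C3 by hydride delivery instead of by the radical closure. It sets out from 12 as obtained, together with its C3 epimer (2S,4aR,6S,8aR)-6-hydroxy-2,5,5,8a-tetramethyloctahydronaphthalen-1(2H)-one F1. The mixture would be oxidised with Dess–Martin periodinane to (2S,4aR,8aR)-2,5,5,8a-tetramethyl-3,4,4a,7,8,8a-hexahydronaphthalene-1,6(2H,5H)-dione F2. F2 would then be reduced with NaBH4 in portions (MeOH–CH2Cl2, −40 °C). The C3 carbonyl has only one substituted α-carbon and should be attacked axially well before the ring B carbonyl, which lies between the quaternary C10 and the methyl-bearing C8; axial attack gives the equatorial alcohol. The sequence comes back to the route at 12.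

Step 10. Proton abstraction at C7 may compete with abstraction from the C12 methyl and give the endocyclic alkene, the conjugated ester may re-form on quenching, or C9 may be protonated from the wrong face. The fallback replaces the anionic deconjugation by an excited-state one and sets out from 16. Irradiation at 254 nm in MeOH containing 1,2-dimethylimidazole should cause photoenolisation by a 1,5-hydrogen shift, which for geometric reasons can only take a hydrogen from the C12 methyl cis to the ester. Base-mediated ketonisation of the dienol at C9 would then give 18 directly, where the route is rejoined. No compound outside the list is formed (F0).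

Step 12. Substitution at C11, which is flanked by the tertiary C9 and the quaternary C10, may be slow enough for the activated oxyphosphonium intermediate to eliminate toward the conjugated 8(12),9(11)-diene or to be intercepted by the hydrazide. The fallback forms the aryl–oxygen bond instead of the alkyl–oxygen bond and sets out from 19. Palladium-catalysed C–O cross-coupling with purchased 7-bromocoumarin (O=c1ccc2ccc(Br)cc2o1; [Pd(allyl)Cl]2, t-BuBrettPhos, Cs2CO3, toluene, 80 °C, zerovalent palladium formed in situ) would arylate the alcohol oxygen without touching the C11–O bond. It comes back to the route at 21. No compound outside the list is formed (F0).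

Further compounds
F1 | step 6 | (2S,4aR,6S,8aR)-6-hydroxy-2,5,5,8a-tetramethyl-3,4,4a,5,6,7,8,8a-octahydronaphthalen-1(2H)-one (C3 epimer of 12, axial alcohol) | O=C1[C@@H](C)CC[C@@H]2C(C)(C)[C@@H](O)CC[C@@]12C
F2 | step 6 | (2S,4aR,8aR)-2,5,5,8a-tetramethyl-3,4,4a,7,8,8a-hexahydronaphthalene-1,6(2H,5H)-dione | O=C1[C@@H](C)CC[C@@H]2C(C)(C)C(=O)CC[C@@]12C
F0 | step 10 | none | none
F0 | step 12 | none | none
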